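**Retrosynthetic overview**

- Feature: ring A is the tetrahydrofuran O1–C2–C3–C4–C5. Its O1–C2 bond joins the C5 oxygen to a benzylic carbon whose aryl group has a para oxygen, so C2 can be made a cation by loss of CO2 from a C2 carboxylate (carboxyl carbon = C1).
- Key disconnection, the only ring closure and the last skeletal event: O1–C2 by anodic decarboxylation of an open-chain 2-aryl-5-hydroxy carboxylate. C2 is set there, trans to the C3 arm.
- C1–C2–C3: amine-catalysed Michael addition of an aldehyde (C6 = CHO, C3 = its α-carbon) to the nitrostyrene from O-benzylvanillin. The catalyst sets C3, and CH2NO2 is later oxidised to CO2H.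
- C4–C7: Evans syn aldol of a pent-4-enoyl imide with O-benzylvanillin. The auxiliary sets C4 and C7, so C3 and C4/C7 are controlled independently.
- Protection: phenols as benzyl ethers, O7 as silyl ether, O6 left free (it could only close a four-membered ring). The free hydroxy acid would lactonise, so it is stored as a γ-lactone and electrolysed as its tetrabutylammonium salt.

Key step: step 11

Remark: locants are those of ring A (O1, C2–C5), with C6 the hydroxymethyl carbon on C3, C7 the carbinol carbon on C4 and C1 the carboxyl carbon that is lost. O-Benzylvanillin and the nitrostyrene are also catalogue items but are made here from vanillin.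

**Route**

Step 1
Reactants: 1 vanillin
Product: 2 O-benzylvanillin (4-benzyloxy-3-methoxybenzaldehyde)
Conditions: BnBr, K2CO3, DMF, 60 °C
Reagents that add atoms: benzyl bromide, BrCc1ccccc1
Why: Williamson ether synthesis: the vanillin phenoxide is benzylated cleanly, and the benzyl ether keeps the phenol out of every basic, reductive and anodic step that follows.

Step 2
Reactants: 2 O-benzylvanillin; 3 nitromethane
Product: 4 (E)-4-benzyloxy-3-methoxy-β-nitrostyrene
Conditions: NH4OAc, AcOH, 100 °C
Reagents that add atoms: none
Why: Henry (nitroaldol) condensation with dehydration gives the conjugated nitroalkene as the thermodynamically favoured E isomer; no stereocentre is formed.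

Step 3
Reactants: 5 (S)-4-benzyloxazolidin-2-one; 6 pent-4-enoyl chloride
Product: 7 (S)-4-benzyl-3-(pent-4-enoyl)oxazolidin-2-one
Conditions: Et3N, DMAP (cat.), CH2Cl2, 0 °C → rt
Reagents that add atoms: none
Why: DMAP-catalysed N-acylation of the oxazolidinone by the acid chloride gives the imide without touching the auxiliary stereocentre.

Step 4
Reactants: 7 pentenoyl imide; 2 O-benzylvanillin
Product: 9 syn-aldol imide (4S,7S), via dibutylboron Z-enolate 8 (not isolated)
Conditions: Bu2BOTf, i-Pr2NEt, CH2Cl2, −78 → 0 °C; then 2, −78 → 0 °C; pH 7 buffer, MeOH, H2O2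
Reagents that add atoms: dibutylboron triflate, CCCCB(CCCC)OS(=O)(=O)C(F)(F)F (its Bu2B unit is held in intermediate 8 only)
Why: Evans syn aldol: soft enolisation gives the Z-boron enolate, which adds to the aldehyde through a closed chair transition state on the face left open by the (S)-benzyl group, so C4 and C7 are set together as the syn (4S,7S) pair with the relative and absolute configuration of the target.

Step 5
Reactants: 9 syn-aldol imide
Product: 10 C7 tert-butyldimethylsilyl ether of 9
Conditions: TBSOTf, 2,6-lutidine, CH2Cl2, −78 → 0 °C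
Reagents that add atoms: tert-butyldimethylsilyl triflate, CC(C)(C)[Si](C)(C)OS(=O)(=O)C(F)(F)F
Why: Silyl ether formation with the silyl triflate and a hindered pyridine base protects the benzylic hydroxyl without retro-aldol, so that O7 cannot compete for the C2 cation in step 11.

Step 6
Reactants: 10 silylated aldol imide
Product: 11 C6 aldehyde (4-oxobutanoyl imide)
Conditions: OsO4 (cat.), NaIO4, 2,6-lutidine, dioxane/H2O (3:1), rt
Reagents that add atoms: sodium periodate, [Na+].[O-]I(=O)(=O)=O (terminal oxidant; the oxygen is passed on through OsO4, O=[Os](=O)(=O)=O)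
Why: Lemieux–Johnson oxidative cleavage (catalytic dihydroxylation, then periodate glycol cleavage) converts the terminal alkene into the C6 aldehyde without the arene damage that ozone risks, and C4 is not enolised under these near-neutral conditions.

Step 7
Reactants: 11 aldehyde; 4 nitrostyrene
Product: 12 γ-nitro aldehyde imide (2R,3R,4S,7S)
Conditions: 4 (1.5 equiv), (R)-α,α-diphenylprolinol trimethylsilyl ether (20 mol%), 4-nitrophenol (20 mol%), toluene, 0 °C → rt
Reagents that add atoms: none
Why: Enamine-catalysed Michael addition of an aldehyde to a nitroalkene: the (R)-diarylprolinol silyl ether forms the E-enamine of 11 and screens one face with its diphenyl(silyloxy)methyl group, so the nitroalkene adds to the open face through the usual synclinal transition state, which sets C3 as R by catalyst control independently of the auxiliary and places C2 syn to it (C2 is erased later).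

Step 8
Reactants: 12 γ-nitro aldehyde imide
Product: 13 nitro diol (2R,3R,4R,7S)
Conditions: LiBH4, MeOH (1 equiv), THF, 0 °C → rt
Reagents that add atoms: none
Why: Hydride reduction with LiBH4 takes the aldehyde and the N-acyl oxazolidinone (directly or after lactonisation of the C6 alkoxide onto the imide) to the two primary alcohols and releases the auxiliary, while the nitroalkane, the silyl ether and the stereocentres C3, C4 and C7 are left alone.

Step 9
Reactants: 13 nitro diol
Product: 15 C1–O6 γ-lactone bearing the free C5 hydroxyl, via hydroxy acid 14 (not isolated)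
Conditions: NaNO2, AcOH, DMSO, 35 °C; then PPTS (cat.), CH2Cl2, rt
Reagents that add atoms: sodium nitrite, [Na+].[O-]N=O; water, O
Why: Nef-type oxidation of a primary nitroalkane to the carboxylic acid with nitrite in acetic acid/DMSO (nitrolic acid, nitrile oxide, hydroxamic acid) leaves C3, C4 and C7 untouched, and the resulting 4-hydroxy acid closes under mild acid to the γ-lactone, a neutral compound that can be purified and stored.

Step 10
Reactants: 15 γ-lactone
Product: 16 tetrabutylammonium 2-aryl-5-hydroxy carboxylate (key-step precursor)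
Conditions: n-Bu4NOH (40% aq., 1.05 equiv), THF, 0 °C → rt; concentrate, azeotrope with toluene, use crude
Reagents that add atoms: tetrabutylammonium hydroxide, CCCC[N+](CCCC)(CCCC)CCCC.[OH-]
Why: Saponification: one equivalent of hydroxide opens the lactone (and any δ-lactone isomer) irreversibly to the carboxylate, which as its salt cannot relactonise and is the species the anode needs; silyl and benzyl ethers are stable to hydroxide at room temperature, and epimerisation at C2 is of no consequence.

Step 11
Reactants: 16 tetrabutylammonium carboxylate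
Product: 17 7-O-silyl-di-O-benzyl derivative of the target (ring A closed)
Conditions: graphite anode, Pt cathode, undivided cell, constant current (5 mA cm−2, ca. 2.2 F mol−1), HFIP (5 equiv), n-Bu4NPF6 (0.05 M), 3 Å MS, MeCN, rt
Reagents that add atoms: none
Why: Hofer–Moest (non-Kolbe) anodic decarboxylation: the carboxylate of 16, whose oxidation is eased by the attached 4-benzyloxy-3-methoxyphenyl ring, gives up one electron at graphite, loses CO2 to the C2 benzylic radical, and this is oxidised at once to the C2 cation, which is stabilised by the para oxygen as a quinone-methide-like oxocarbenium ion. The closest known reaction type is the decarboxylative etherification of arylacetic and other cation-stabilised acids at carbon anodes in non-nucleophilic media with added alcohols; here the alcohol is tethered. Ring A closes by 5-exo attack of the C5 hydroxyl on the planar C2 cation (O1–C2 bond), the proton passing to carboxylate or to the hexafluoroisopropoxide made at the cathode. The new C2 stereocentre is set by C3 and C4: the aryl group takes the face of the forming ring opposite the cis-disposed C6 and C7 arms, so the 2,3-trans ring should result and the all-cis alternative is avoided, and both C2 epimers of 16 give the same cation. Among the oxygens, O6 could only close an oxetane, O7 is a hindered silyl ether, and the medium offers no better nucleophile than O5. The electron transfer is selective because the carboxylate-bearing arene is the most easily oxidised site, the charge is limited to a little over two electrons per molecule, and the bulk becomes mildly basic as the run proceeds, so the salt does not lactonise.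

Step 12
Reactants: 17 7-O-silyl-di-O-benzyl derivative of the target
Product: 18 di-O-benzyl derivative of the target
Conditions: Bu4NF, THF, 0 °C → rt
Reagents that add atoms: none
Why: Fluoride-mediated desilylation driven by the Si–F bond frees the C7 hydroxyl while the phenols are still benzylated, so no base meets a free para-hydroxybenzyl system that could epimerise C2 or C7 through a quinone methide.

Step 13
Reactants: 18 di-O-benzyl derivative of the target
Product: 19 target
Conditions: H2 (1 atm), 10% Pd/C, EtOAc, rt
Reagents that add atoms: none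
Why: Catalytic hydrogenolysis of the two aryl benzyl ethers over Pd/C in neutral ethyl acetate is much faster than cleavage of the benzylic C2–O1 bond or the C7 carbinol, so stopping after uptake of two equivalents of hydrogen should give the target with all four stereocentres intact.

**Compound list**

1 | vanillin | COc1cc(C=O)ccc1O | starting material
2 | O-benzylvanillin (4-benzyloxy-3-methoxybenzaldehyde) | COc1cc(C=O)ccc1OCc1ccccc1 | intermediate
3 | nitromethane | C[N+](=O)[O-] | starting material
4 | (E)-4-benzyloxy-3-methoxy-β-nitrostyrene | COc1cc(/C=C/[N+](=O)[O-])ccc1OCc1ccccc1 | intermediate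
5 | (S)-4-benzyloxazolidin-2-one | O=C1N[C@@H](Cc2ccccc2)CO1 | starting material
6 | pent-4-enoyl chloride | C=CCCC(=O)Cl | starting material
7 | (S)-4-benzyl-3-(pent-4-enoyl)oxazolidin-2-one | C=CCCC(=O)N1[C@@H](Cc2ccccc2)COC1=O | intermediate
8 | dibutylboron (Z)-enolate of 7 | CCCCB(CCCC)O/C(=C\CC=C)N1[C@@H](Cc2ccccc2)COC1=O | intermediate (not isolated)
9 | (4S)-4-benzyl-3-[(2S)-2-[(S)-(4-benzyloxy-3-methoxyphenyl)(hydroxy)methyl]pent-4-enoyl]oxazolidin-2-one (syn aldol; C4 S, C7 S) | C=CC[C@@H]([C@H](O)c1ccc(OCc2ccccc2)c(OC)c1)C(=O)N1[C@@H](Cc2ccccc2)COC1=O | intermediate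
10 | C7 tert-butyldimethylsilyl ether of 9 (C4 S, C7 S) | C=CC[C@@H]([C@H](O[Si](C)(C)C(C)(C)C)c1ccc(OCc2ccccc2)c(OC)c1)C(=O)N1[C@@H](Cc2ccccc2)COC1=O | intermediate
11 | (4S)-4-benzyl-3-[(2S)-2-[(S)-(4-benzyloxy-3-methoxyphenyl)(tert-butyldimethylsilyloxy)methyl]-4-oxobutanoyl]oxazolidin-2-one (C6 aldehyde) | O=CC[C@@H]([C@H](O[Si](C)(C)C(C)(C)C)c1ccc(OCc2ccccc2)c(OC)c1)C(=O)N1[C@@H](Cc2ccccc2)COC1=O | intermediate
12 | γ-nitro aldehyde imide: C6 aldehyde, C3 bearing the 1-aryl-2-nitroethyl group, C5 imide (2R,3R,4S,7S) | O=C[C@H]([C@@H](C[N+](=O)[O-])c1ccc(OCc2ccccc2)c(OC)c1)[C@@H]([C@H](O[Si](C)(C)C(C)(C)C)c1ccc(OCc2ccccc2)c(OC)c1)C(=O)N1[C@@H](Cc2ccccc2)COC1=O | intermediate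
13 | nitro diol: C5 and C6 primary alcohols, C1 as CH2NO2, O7 silylated (2R,3R,4R,7S) | OC[C@H]([C@@H](C[N+](=O)[O-])c1ccc(OCc2ccccc2)c(OC)c1)[C@@H]([C@H](O[Si](C)(C)C(C)(C)C)c1ccc(OCc2ccccc2)c(OC)c1)CO | intermediate
14 | free 2-aryl-5-hydroxy acid with free C6 hydroxyl and silylated O7 (2R,3S,4R,7S; either C2 epimer serves) | OC[C@H]([C@@H](C(=O)O)c1ccc(OCc2ccccc2)c(OC)c1)[C@@H]([C@H](O[Si](C)(C)C(C)(C)C)c1ccc(OCc2ccccc2)c(OC)c1)CO | intermediate (not isolated)
15 | (3R,4S)-3-(4-benzyloxy-3-methoxyphenyl)-4-[(1S,2R)-1-(4-benzyloxy-3-methoxyphenyl)-1-(tert-butyldimethylsilyloxy)-3-hydroxypropan-2-yl]dihydrofuran-2(3H)-one (C1–O6 γ-lactone, free C5 hydroxyl) | OC[C@H]([C@H](O[Si](C)(C)C(C)(C)C)c1ccc(OCc2ccccc2)c(OC)c1)[C@@H]3COC(=O)[C@H]3c1ccc(OCc2ccccc2)c(OC)c1 | intermediate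
16 | tetrabutylammonium salt of acid 14 (key-step precursor) | OC[C@H]([C@@H](C(=O)[O-])c1ccc(OCc2ccccc2)c(OC)c1)[C@@H]([C@H](O[Si](C)(C)C(C)(C)C)c1ccc(OCc2ccccc2)c(OC)c1)CO.CCCC[N+](CCCC)(CCCC)CCCC | intermediate
17 | [(2S,3R,4R)-2-(4-benzyloxy-3-methoxyphenyl)-4-[(S)-(4-benzyloxy-3-methoxyphenyl)(tert-butyldimethylsilyloxy)methyl]tetrahydrofuran-3-yl]methanol | COc1cc([C@@H](O[Si](C)(C)C(C)(C)C)[C@H]2CO[C@H](c3ccc(OCc4ccccc4)c(OC)c3)[C@H]2CO)ccc1OCc1ccccc1 | intermediate
18 | di-O-benzyl derivative of the target | COc1cc([C@@H](O)[C@H]2CO[C@H](c3ccc(OCc4ccccc4)c(OC)c3)[C@H]2CO)ccc1OCc1ccccc1 | intermediate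
19 | [(2S,3R,4R)-4-[(S)-hydroxy(4-hydroxy-3-methoxyphenyl)methyl]-2-(4-hydroxy-3-methoxyphenyl)tetrahydrofuran-3-yl]methanol | COc1cc([C@@H](O)[C@H]2CO[C@H](c3ccc(O)c(OC)c3)[C@H]2CO)ccc1O | target

**Step count**

Total steps: 13. Longest linear sequence: 11 steps (steps 1, 4, 5, 6, 7, 8, 9, 10, 11, 12, 13).

**Steps most likely to fail**

Step 11 (key step). The cation may lose the C3 proton or be taken by adventitious nucleophiles before ring closure. The second electron-rich arene or the product may be oxidised once the carboxylate is depleted. Closure under kinetic control may also give some 2,3-cis ring. The fallback sets out from 16 and separates cation formation from ring closure. The salt 16 would be electrolysed at graphite in methanol at 0 °C, the classical medium for this reaction, so that the solvent takes the cation and gives the C2 methyl ether F1 (either C2 epimer), together with any 17 formed directly. Catalytic camphorsulfonic acid in CH2Cl2 at 0 °C would then re-ionise the more basic, less hindered methyl ether and close ring A by SN1 etherification under thermodynamic control. This comes back to the route at 17.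

Step 7. Enamine formation and addition may be slow with this β-branched aldehyde. Facial selectivity at C3 may be eroded if the neighbouring C4 centre opposes the catalyst, and the product aldehyde may epimerise at C3 on handling. The fallback sets out from 11 and puts an auxiliary directly on C6. Pinnick oxidation (NaClO2, NaH2PO4, 2-methyl-2-butene, t-BuOH/H2O) would give the carboxylic acid F2. Mixed-anhydride coupling (PivCl, Et3N, then (R)-4-benzyloxazolidin-2-one, LiCl, THF) would give the bis-imide F3. Its unbranched CH2 imide would be enolised selectively (TiCl4, i-Pr2NEt, CH2Cl2, −78 °C), and the titanium enolate would add to nitrostyrene 4 on the face opposite the benzyl group of the (R)-auxiliary, giving the nitro bis-imide F4 with C3 as required. LiBH4 would then reduce both imides. This comes back to the route at 13 (either C2 epimer, which is immaterial).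

Step 9. The free hydroxyls may be nitrosated or may intercept the nitrile oxide intermediate, the oxidation may stall, and warm acetic acid may begin to remove the silyl ether. The fallback sets out from 12 and does the oxidation on a substrate without free hydroxyls. NaBH4 (THF/EtOH, 0 °C) would reduce only the aldehyde, and the C6 alkoxide would expel the auxiliary to give the nitro lactone F5 (C5 acyl on O6). The same nitrite oxidation (NaNO2, AcOH, DMSO, 35 °C) would give the lactone acid F6. Excess LiBH4 in THF would reduce the lactone while the lithium carboxylate stays inert, and mild acidic work-up would let the hydroxy acid 14 close. This comes back to the route at 15.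

**Further compounds**

F1 | step 11 | C2 methyl ether of the open-chain diol (C2 epimers; C3, C4, C7 as in 16) | OC[C@H](C(OC)c1ccc(OCc2ccccc2)c(OC)c1)[C@@H]([C@H](O[Si](C)(C)C(C)(C)C)c1ccc(OCc2ccccc2)c(OC)c1)CO
F2 | step 7 | C6 carboxylic acid from aldehyde 11 | OC(=O)C[C@@H]([C@H](O[Si](C)(C)C(C)(C)C)c1ccc(OCc2ccccc2)c(OC)c1)C(=O)N1[C@@H](Cc2ccccc2)COC1=O
F3 | step 7 | bis-imide: C5 on the (S)-auxiliary, C6 on (R)-4-benzyloxazolidin-2-one | O=C(C[C@@H]([C@H](O[Si](C)(C)C(C)(C)C)c1ccc(OCc2ccccc2)c(OC)c1)C(=O)N1[C@@H](Cc2ccccc2)COC1=O)N1[C@H](Cc2ccccc2)COC1=O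
F4 | step 7 | nitro bis-imide Michael adduct (C3 as required, C2 unassigned) | O=C([C@H](C(C[N+](=O)[O-])c1ccc(OCc2ccccc2)c(OC)c1)[C@@H]([C@H](O[Si](C)(C)C(C)(C)C)c1ccc(OCc2ccccc2)c(OC)c1)C(=O)N1[C@@H](Cc2ccccc2)COC1=O)N1[C@H](Cc2ccccc2)COC1=O
F5 | step 9 | nitro γ-lactone (C5 acyl on O6) | O=C1OC[C@H]([C@@H](C[N+](=O)[O-])c2ccc(OCc3ccccc3)c(OC)c2)[C@H]1[C@H](O[Si](C)(C)C(C)(C)C)c1ccc(OCc2ccccc2)c(OC)c1
F6 | step 9 | lactone acid (C5 acyl on O6, C1 carboxylic acid) | O=C1OC[C@H]([C@@H](C(=O)O)c2ccc(OCc3ccccc3)c(OC)c2)[C@H]1[C@H](O[Si](C)(C)C(C)(C)C)c1ccc(OCc2ccccc2)c(OC)c1
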